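The pitfall is to read the high early share of target as the selectivity of this flask: in both earlier runs target sinks while isomer of the product climbs, so the share is a clock, not a constant.

common to all: gas 1.4 mM (held)
- Friday's: starting material 0.038 M; run made earlier
- Sunday's: starting material 0.059 M; run made earlier
- flask: starting material 0.027 M; time 8.0 h

- Friday's (time / h: target / %, isomer of the product / %, starting material / %): 0.417: 17.7, 0.9, 50.9; 1.33: 17.4, 4.2, 49.3; 2.00: 16.9, 5.1, 48.4; 3.00: 16.3, 8.5, 47.9; 5.00: 15.7, 13.4, 44.1
- Sunday's (time / h: target / %, isomer of the product / %, starting material / %): 1.00: 18.4, 2.2, 49.4; 2.00: 17.3, 5.4, 48.3; 3.00: 16.2, 7.4, 47.3; 4.00: 16.1, 11.5, 46.1; 5.00: 15.9, 12.3, 45.1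

(each reading ± 0.5 percentage points)

- at the start none of reagent is dissolved
- what was read earlier has a scatter of 0.5 percentage points, one standard deviation
- steps under discussion: starting material + reagent <-> target; starting material + reagent <-> isomer of the product; starting material <-> dormant form; gas <-> reagent

1. share of target in target plus isomer of the product at 25 s
2. share of target in target plus isomer of the product at 12 min
3. share of target in target plus isomer of the product at 8.0 h

I keep a ledger of starting material, the limiting reagent in the usual sense, and over the span of the readings I freeze reagent at the saturation value 1.4 mM, which makes each step pseudo-first-order. The percentages support this: at 5.00 h, target reads 15.7 % on Friday's charge of 0.038 M and 15.9 % on Sunday's charge of 0.059 M. Friday's entries at that time are starting material 44.1 %, target 15.7 % and isomer 13.4 %; the missing 26.8 % I book as dormant form, and the ledger closes.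

Everything except isomer I call the pool, and target is a share φ = 18.1 % of it. From the decline of the pool in both runs I take the drain constant λ, the fraction of the pool passing net into isomer per hour, 0.0283 h⁻¹.

After time t the pool is exp(−λt) of the charge. My share at 8.0 h is therefore 41.6 %, and at 12 min it is 97.0 %. Friday's first reading, at 0.417 h, comes later than both 12 min and 25 s, so my share at 12 min assumes that φ already stands by then, and at 25 s I make no such assumption and reckon nothing.

The forecast, holding that “The data show no clear reversal, though isomer equilibrium is poorly defined”, gives 98.7 % (96.5 % to 99.8 %), 96.8 % (94.5 % to 98.2 %) and 42.5 % (39 % to 46.5 %). Its last value stands above mine.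

The flask gives 98.5 %, 96.3 % and 43.3 %, each inside the forecast's range. In the flask at 8.00 h, isomer over starting material is 0.459, against 2.66 at equilibrium of that step, so its way back runs at 17.3 % of the forward rate. Put to use once more, λ and φ set target level with isomer at ln(1 + φ)/λ = 5.88 h; the flask stands level at 6.12 h.

    starting material + reagent ⇌ target (K = 250 M⁻¹, k = 45.0 M⁻¹ min⁻¹)
    starting material + reagent ⇌ isomer of the product (K = 1900 M⁻¹, k = 0.670 M⁻¹ min⁻¹)
    starting material ⇌ dormant form (K = 0.600, k = 0.140 min⁻¹)
    gas ⇌ reagent, rate k4*(csat - [reagent]) (kL = 5.30 min⁻¹)

Neither φ nor λ contains the charge, so for the neighbour flask with 0.0067 M of starting material they give 41.6 % again at 8.0 h. The computed share there is 43.3 %, with isomer at 19.1 %.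

(Readings and results are calculated with made-up constants, noise included.)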